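**Retrosynthetic overview**
1. Target ⇐ its 13-O-TES ether ⇐ exocyclic 8(17)-en-7-one, by cobalt-hydride H-atom-transfer alkene isomerisation into conjugation.
2. 8(17)-En-7-one ⇐ 6β-acetoxy-Δ7-ene, by singlet-oxygen ene reaction (O to C7) and Kornblum dehydration.
3. 6β-OAc ⇐ 7-en-6-one (α-face hydride reduction sets C6, then acetylation) ⇐ Δ7-ene, by allylic oxidation at C6.
4. Δ7-Ene ⇐ (+)-manool TES ether, by Co–H isomerisation of the 8(17)-alkene; C5, C10 and C13 are bought with manool.
5. Ring order: no ring is formed; rings A and B (trans-decalin) come intact from manool and only ring B is re-functionalised.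

Assumption: (+)-manool, (13R)-labda-8(17),14-dien-13-ol (CAS 596-85-0), is bought as the chiral-pool starting material.

Step 1
Reactants: 1 (+)-manool, (13R)-labda-8(17),14-dien-13-ol
Product: 2 (13R)-13-(triethylsilyloxy)labda-8(17),14-diene
Conditions: TESOTf, 2,6-lutidine, CH2Cl2, −78 to 0 °C
Reagents that add atoms: triethylsilyl trifluoromethanesulfonate (TESOTf) CC[Si](CC)(CC)OS(=O)(=O)C(F)(F)F
Why: Silyl-ether protection of the tertiary allylic alcohol under basic, non-ionising conditions masks the only OH before the Cr(VI) and acylation steps and touches no stereocentre.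

Step 2
Reactants: 2 (13R)-13-(triethylsilyloxy)labda-8(17),14-diene
Product: 3 (13R)-13-(triethylsilyloxy)labda-7,14-diene
Conditions: Co(salen-tBu,tBu)Cl (5 mol %), PhSiH3 (5 mol %), benzene, rt
Reagents that add atoms: none
Why: Cobalt-hydride HAT alkene isomerisation (Shenvi type) adds H• to the terminal C17 and returns H• from the less hindered C7–H2 of the tertiary C8 radical, giving the trisubstituted Δ7-alkene, while the vinyl group (no allylic H) cannot migrate and no stereocentre changes.

Step 3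
Reactants: 3 (13R)-13-(triethylsilyloxy)labda-7,14-diene
Product: 4 (13R)-13-(triethylsilyloxy)labda-7,14-dien-6-one
Conditions: CrO3, 3,5-dimethylpyrazole, CH2Cl2, −20 °C
Reagents that add atoms: chromium trioxide O=[Cr](=O)=O
Why: Allylic oxidation with CrO3·3,5-dimethylpyrazole (Salmond conditions) converts the only allylic CH2 (C6) into the conjugated 7-en-6-one, as is usual for drim-7-enes, and leaves the trans ring fusion (5α-H) intact.

Step 4
Reactants: 4 (13R)-13-(triethylsilyloxy)labda-7,14-dien-6-one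
Product: 5 (13R)-13-(triethylsilyloxy)labda-7,14-dien-6β-ol
Conditions: NaBH4, CeCl3·7H2O, MeOH, −40 to 0 °C
Reagents that add atoms: none
Why: Luche 1,2-reduction delivers hydride to the open α-face because the β-face of C6 is blocked by the syn-axial C10 and C4β methyl groups, so the axial 6β-alcohol forms and C6 is set.

Step 5
Reactants: 5 (13R)-13-(triethylsilyloxy)labda-7,14-dien-6β-ol
Product: 6 (13R)-6β-acetoxy-13-(triethylsilyloxy)labda-7,14-diene
Conditions: Ac2O, DMAP, Et3N, CH2Cl2, rt to 40 °C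
Reagents that add atoms: acetic anhydride CC(=O)OC(C)=O
Why: DMAP-catalysed acylation (Steglich-type acetylation) esterifies the hindered axial secondary alcohol with retention at C6.

Step 6
Reactants: 6 (13R)-6β-acetoxy-13-(triethylsilyloxy)labda-7,14-diene
Product: 9 (13R)-6β-acetoxy-13-(triethylsilyloxy)labda-8(17),14-dien-7-one, via 7α-hydroperoxide 7 (not isolated), via 7α-peroxyacetate 8 (not isolated)
Conditions: O2, TPP (cat.), hν, CH2Cl2, 0 °C; then Ac2O, pyridine, DMAP (cat.), 0 °C to rt
Reagents that add atoms: dioxygen O=O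
Why: In the Schenck ene reaction singlet oxygen must bond to C7, because the only abstractable allylic hydrogens sit on the C8 substituents (the CH3 group is preferred in a 1-methylcyclohexene, and the C6–H is equatorial and geminal to OAc), and Kornblum–DeLaMare-type dehydration of the secondary peroxyacetate then gives the 7-ketone without touching C6.

Step 7
Reactants: 9 (13R)-6β-acetoxy-13-(triethylsilyloxy)labda-8(17),14-dien-7-one
Product: 10 (13R)-6β-acetoxy-13-(triethylsilyloxy)labda-8,14-dien-7-one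
Conditions: Co(salen-tBu,tBu)Cl (5 mol %), PhSiH3 (5 mol %), benzene, rt
Reagents that add atoms: none
Why: Cobalt-hydride HAT isomerisation (the reversible H• transfer known from catalytic chain transfer of methacrylates) adds H• to the exocyclic CH2, and the α-keto C8 radical can only lose the 9α-H, giving the tetrasubstituted conjugated 8-en-7-one as thermodynamic sink with no enolisation at C6.

Step 8
Reactants: 10 (13R)-6β-acetoxy-13-(triethylsilyloxy)labda-8,14-dien-7-one
Product: 11 (5S,6S,10S,13R)-6β-acetoxy-13-hydroxylabda-8,14-dien-7-one (CNP0328351.1)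
Conditions: HF·pyridine, pyridine, THF, 0 °C to rt
Reagents that add atoms: none
Why: Fluoride-driven desilylation (Si–F bond formation) under pyridine-buffered conditions frees the tertiary allylic alcohol without ionising it or cleaving or epimerising the 6β-acetate.

**Compound list**
1 | (+)-manool, (13R)-labda-8(17),14-dien-13-ol (5α-H, 9α-H, 10β-CH3) | C=C[C@](C)(O)CC[C@H]1C(=C)CC[C@H]2C(C)(C)CCC[C@]12C | starting material
2 | (13R)-13-(triethylsilyloxy)labda-8(17),14-diene | C=C[C@](C)(O[Si](CC)(CC)CC)CC[C@H]1C(=C)CC[C@H]2C(C)(C)CCC[C@]12C | intermediate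
3 | (13R)-13-(triethylsilyloxy)labda-7,14-diene | C=C[C@](C)(O[Si](CC)(CC)CC)CC[C@H]1C(C)=CC[C@H]2C(C)(C)CCC[C@]12C | intermediate
4 | (13R)-13-(triethylsilyloxy)labda-7,14-dien-6-one | C=C[C@](C)(O[Si](CC)(CC)CC)CC[C@H]1C(C)=CC(=O)[C@H]2C(C)(C)CCC[C@]12C | intermediate
5 | (13R)-13-(triethylsilyloxy)labda-7,14-dien-6β-ol | C=C[C@](C)(O[Si](CC)(CC)CC)CC[C@H]1C(C)=C[C@@H](O)[C@H]2C(C)(C)CCC[C@]12C | intermediate
6 | (13R)-6β-acetoxy-13-(triethylsilyloxy)labda-7,14-diene | C=C[C@](C)(O[Si](CC)(CC)CC)CC[C@H]1C(C)=C[C@@H](OC(C)=O)[C@H]2C(C)(C)CCC[C@]12C | intermediate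
7 | (13R)-6β-acetoxy-7α-hydroperoxy-13-(triethylsilyloxy)labda-8(17),14-diene (7α-hydroperoxide, not isolated) | C=C[C@](C)(O[Si](CC)(CC)CC)CC[C@H]1C(=C)[C@H](OO)[C@@H](OC(C)=O)[C@H]2C(C)(C)CCC[C@]12C | intermediate
8 | (13R)-6β-acetoxy-7α-(acetylperoxy)-13-(triethylsilyloxy)labda-8(17),14-diene (7α-peroxyacetate, not isolated) | C=C[C@](C)(O[Si](CC)(CC)CC)CC[C@H]1C(=C)[C@H](OOC(C)=O)[C@@H](OC(C)=O)[C@H]2C(C)(C)CCC[C@]12C | intermediate
9 | (13R)-6β-acetoxy-13-(triethylsilyloxy)labda-8(17),14-dien-7-one | C=C[C@](C)(O[Si](CC)(CC)CC)CC[C@H]1C(=C)C(=O)[C@@H](OC(C)=O)[C@H]2C(C)(C)CCC[C@]12C | intermediate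
10 | (13R)-6β-acetoxy-13-(triethylsilyloxy)labda-8,14-dien-7-one | C=C[C@](C)(O[Si](CC)(CC)CC)CCC1=C(C)C(=O)[C@@H](OC(C)=O)[C@H]2C(C)(C)CCC[C@]12C | intermediate
11 | (5S,6S,10S,13R)-6β-acetoxy-13-hydroxylabda-8,14-dien-7-one | C=C[C@](C)(O)CCC1=C(C)C(=O)[C@@H](OC(C)=O)[C@H]2C(C)(C)CCC[C@]12C | target

**Totals and risks**
Total step count: 8. Longest linear sequence: 8 steps (fully linear from 1).

The three steps most likely to fail:

Step 2. The Co–H isomerisation may over-run to the tetrasubstituted Δ8(9)-alkene, or the C8 radical may add to the vinyl group. The fallback sets out from 2 and comes back at 3. The exocyclic alkene is epoxidised from the α-face with mCPBA/NaHCO3 (the hindered vinyl group reacts far more slowly) to (13R)-8α,17-epoxy-13-(triethylsilyloxy)labd-14-ene F1. The spiro-epoxide is opened at its CH2 terminus with LiEt3BH to the tertiary alcohol (13R)-13-(triethylsilyloxy)labd-14-en-8α-ol F2, the 13-O-TES ether of sclareol. Burgess dehydration (syn-elimination through the cis 7α-H, benzene, 50 °C) then gives 3, and any 8(17)-isomer 2 is separated and recycled.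

Step 6. The ene reaction on the electron-poor allylic acetate may be too slow or give hydroperoxide mixtures. The fallback sets out from 6 and comes back at 9. mCPBA epoxidation of the trisubstituted alkene from the α-face gives (13R)-6β-acetoxy-7α,8α-epoxy-13-(triethylsilyloxy)labd-14-ene F3. Cp2TiCl (from Cp2TiCl2 and Mn, THF; Nugent–RajanBabu opening to the tertiary C8 radical, then β-hydride elimination) gives the allylic alcohol (13R)-6β-acetoxy-13-(triethylsilyloxy)labda-8(17),14-dien-7α-ol F4. Dess–Martin oxidation gives 9.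

Step 7. HAT isomerisation of the hindered α-methylene ketone may stall or give some conjugate reduction. The fallback sets out from 9 and comes back at 10. Rhodium-catalysed 1,4-hydrosilylation (Et3SiH, RhCl(PPh3)3) gives the tetrasubstituted silyl enol ether (13R)-6β-acetoxy-7,13-bis(triethylsilyloxy)labda-7,14-diene F5. Saegusa–Ito oxidation (Pd(OAc)2, MeCN), with β-hydride loss of the 9α-H, gives 10.

**Further compounds**
F1 | step 2 | (13R)-8α,17-epoxy-13-(triethylsilyloxy)labd-14-ene | C=C[C@](C)(O[Si](CC)(CC)CC)CC[C@H]1[C@@]3(CO3)CC[C@H]2C(C)(C)CCC[C@]12C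
F2 | step 2 | (13R)-13-(triethylsilyloxy)labd-14-en-8α-ol | C=C[C@](C)(O[Si](CC)(CC)CC)CC[C@H]1[C@](C)(O)CC[C@H]2C(C)(C)CCC[C@]12C
F3 | step 6 | (13R)-6β-acetoxy-7α,8α-epoxy-13-(triethylsilyloxy)labd-14-ene | C=C[C@](C)(O[Si](CC)(CC)CC)CC[C@H]1[C@]3(C)O[C@@H]3[C@@H](OC(C)=O)[C@H]2C(C)(C)CCC[C@]12C
F4 | step 6 | (13R)-6β-acetoxy-13-(triethylsilyloxy)labda-8(17),14-dien-7α-ol | C=C[C@](C)(O[Si](CC)(CC)CC)CC[C@H]1C(=C)[C@H](O)[C@@H](OC(C)=O)[C@H]2C(C)(C)CCC[C@]12C
F5 | step 7 | (13R)-6β-acetoxy-7,13-bis(triethylsilyloxy)labda-7,14-diene | C=C[C@](C)(O[Si](CC)(CC)CC)CC[C@H]1C(C)=C(O[Si](CC)(CC)CC)[C@@H](OC(C)=O)[C@H]2C(C)(C)CCC[C@]12C
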